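**Retrosynthetic overview**
1. The target is a trans-fused dictyol-type hydroazulene: ring fusion C1/C5, cyclopentene C3=C4(CH3), C6–OH, side chain on C7, C9–OH and C10=CH2 in the seven-membered ring.
2. Enabling feature: in the seven-membered ring the carbinol carbon C6 lies between C5 and C7 (a three-carbon oxyallyl unit) and faces the four-carbon segment C8–C9–C10–C1, whose C9–OH/C10=CH2 allylic alcohol is a transposed C9=C10(CH3) alkene, the remnant of a 2-methylbuta-1,3-diene. C4 and C5 of the cyclopentene can be an epoxide, so C6–C5–C4(CH3)–C3–C2–C1–C10(CH3)–C9 is the carbon chain of geraniol, with C8 as one added methylene.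
3. Key disconnection: C7–C8 and C1–C5, made together by an intramolecular (4+3) cycloaddition of an acyclic, geraniol-derived epoxy enol silane. Both rings form in this operation (the five-membered ring through C1–C5, the seven-membered ring through both bonds), and the Sharpless epoxide relays absolute configuration to C5 and C1.
4. After the bicycle: C7–C11 by enolate alkylation with the triflate of ethyl (S)-lactate, C6–OH by reduction with lactonisation, C9–OH/C10=CH2 by epoxidation and isomerisation, C3=C4 by dehydration of the C4 carbinol left by the epoxide.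
5. Side chain end: lactone to C12 aldehyde, Felkin-selective Mukaiyama aldol (C12), acetylation, CBS reduction (C14), desilylation.

Key step: step 9

Remark: positions are numbered as in the dictyol skeleton (C1/C5 ring fusion, C2–C4 in the five-membered ring, C6–C10 in the seven-membered ring, side chain C11–C15); the carbinol epimers of 7 are carried as a mixture because that centre is oxidised in step 7.

**Route**

Step 1
Reactants: 1 geranyl acetate
Product: 2 (2E,6E)-3,7-dimethyl-8-oxoocta-2,6-dien-1-yl acetate
Conditions: SeO2 (1.2 equiv), 95% EtOH, reflux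
Reagents that add atoms: selenium dioxide, O=[Se]=O
Why: SeO2 allylic oxidation (ene reaction then [2,3] shift) attacks the E-methyl group of the terminal trisubstituted alkene selectively and, used in stoichiometric amount, should carry it on to the E-enal without forming a stereocentre.

Step 2
Reactants: 2 (2E,6E)-3,7-dimethyl-8-oxoocta-2,6-dien-1-yl acetate
Product: 3 (2E,6E)-3,7-dimethylnona-2,6,8-trien-1-yl acetate
Conditions: Ph3PCH3Br, KOtBu, THF, 0 °C; then 2, −78 to 0 °C
Reagents that add atoms: methyltriphenylphosphonium bromide, C[P+](c1ccccc1)(c1ccccc1)c1ccccc1.[Br-]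
Why: Wittig methylenation of the enal by the non-stabilised ylide is much faster than attack on the acetate and leaves the E-trisubstituted alkene untouched, giving the 2-methylbuta-1,3-diene terminus.

Step 3
Reactants: 3 (2E,6E)-3,7-dimethylnona-2,6,8-trien-1-yl acetate
Product: 4 (2E,6E)-3,7-dimethylnona-2,6,8-trien-1-ol
Conditions: K2CO3 (cat.), MeOH, rt
Reagents that add atoms: none
Why: base-catalysed transesterification frees the allylic alcohol that will direct the epoxidation, and no stereocentre is involved.

Step 4
Reactants: 4 (2E,6E)-3,7-dimethylnona-2,6,8-trien-1-ol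
Product: 5 [(2R,3R)-3-methyl-3-[(3E)-4-methylhexa-3,5-dien-1-yl]oxiran-2-yl]methanol
Conditions: Ti(OiPr)4 (10 mol%), D-(−)-diethyl tartrate (12 mol%), tBuOOH, 4 Å MS, CH2Cl2, −20 °C
Reagents that add atoms: tert-butyl hydroperoxide, CC(C)(C)OO
Why: Sharpless asymmetric epoxidation acts only on the allylic alcohol alkene, and the D-(−)-tartrate ligand delivers oxygen to the face that gives the (2R,3R)-epoxide, which fixes the future C4 and, after inversion in step 9, C5.

Step 5
Reactants: 5 (2R,3R)-epoxy alcohol
Product: 6 (2S,3R)-3-methyl-3-[(3E)-4-methylhexa-3,5-dien-1-yl]oxirane-2-carbaldehyde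
Conditions: PhI(OAc)2, TEMPO (10 mol%), CH2Cl2, rt
Reagents that add atoms: none
Why: TEMPO-catalysed oxidation stops at the aldehyde under near-neutral conditions that preserve the epoxide and the diene.

Step 6
Reactants: 6 epoxy aldehyde
Product: 7 1-[(2R,3R)-3-methyl-3-[(3E)-4-methylhexa-3,5-dien-1-yl]oxiran-2-yl]ethan-1-ol (both carbinol epimers)
Conditions: MeMgBr, THF, −78 °C
Reagents that add atoms: methylmagnesium bromide, C[Mg]Br
Why: Grignard addition to the aldehyde is faster than epoxide opening at low temperature, and the new carbinol centre is removed in step 7.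

Step 7
Reactants: 7 epoxy carbinol
Product: 8 1-[(2S,3R)-3-methyl-3-[(3E)-4-methylhexa-3,5-dien-1-yl]oxiran-2-yl]ethan-1-one
Conditions: Dess–Martin periodinane, pyridine, CH2Cl2, 0 °C to rt
Reagents that add atoms: none
Why: Dess–Martin oxidation of the secondary alcohol gives the α,β-epoxy methyl ketone without touching the epoxide stereocentres.

Step 8
Reactants: 8 epoxy methyl ketone
Product: 10 triethylsilyl enol ether of 8 [triethyl({1-[(2S,3R)-3-methyl-3-[(3E)-4-methylhexa-3,5-dien-1-yl]oxiran-2-yl]ethenyl}oxy)silane], via lithium enolate 9 (not isolated)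
Conditions: LiN(iPr)2, THF, −78 °C; then Et3SiCl, −78 to 0 °C
Reagents that add atoms: chlorotriethylsilane, CC[Si](Cl)(CC)CC
Why: kinetic deprotonation of the methyl group (the only readily enolisable position) and O-silylation give the 2-silyloxyallyl epoxide needed for the cycloaddition.

Step 9
Reactants: 10 triethylsilyl enol ether of 8
Product: 13 trans-fused hydroazulenone (1S,4R,5R; C6 ketone; C9=C10(CH3) alkene; C4 methyl and OSiEt3), via silyl epoxonium triflate 11 (not isolated), via silyl oxocarbenium triflate 12 (not isolated)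
Conditions: Et3SiOTf (0.2 equiv), CH2Cl2, −78 °C; Et3N quench
Reagents that add atoms: none
Why: Et3SiOTf silylates the epoxide oxygen to give 11, whose C5–O bond is aligned with the enol silane π-system; the diene terminus C1 then displaces that oxygen from C5 in an SN2-like manner while the enol silane terminus C7 bonds to C8, and the silyloxocarbenium ion 12 returns Et3Si+ to triflate, so the catalyst turns over and the epoxide oxygen ends as the C4 silyl ether. The closest known reaction type is the silyl-triflate-catalysed intramolecular (4+3) cycloaddition of epoxy enol silanes that carry a diene on a two-carbon tether at the distal epoxide carbon, a concerted asynchronous process that transfers epoxide chirality. The five-membered ring closes by C1–C5 bond formation with opening of the epoxide at its enol-silane-bearing carbon (both epoxide carbons end up in the new ring), and the seven-membered ring closes by union of the four-carbon diene C8–C9–C10–C1 with the three-carbon silyloxyallyl unit C5–C6–C7. C5 is set by inversion at the epoxide carbon, C4 keeps the epoxide configuration (the E-epoxide points the tether toward the diene), and C1 is set by the E geometry of the C1=C10 bond together with the extended, chair-like arrangement of diene and allyl unit, which places H1 and H5 trans. The step needs trans over cis ring fusion, which the substrate should secure because in the compact arrangement the OSiEt3 group on C6 lies over the C10 methyl of the diene, and it needs opening at C5 and not at the tertiary C4, which the allylic activation of C5 and the tether, which cannot reach C4 in a ring of sensible size, should favour.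

Step 10
Reactants: 14 ethyl (S)-lactate
Product: 15 ethyl (2S)-2-{[(trifluoromethyl)sulfonyl]oxy}propanoate
Conditions: Tf2O, 2,6-lutidine, CH2Cl2, −78 to 0 °C
Reagents that add atoms: trifluoromethanesulfonic anhydride, O=S(=O)(OS(=O)(=O)C(F)(F)F)C(F)(F)F
Why: O-sulfonylation of the lactate hydroxyl proceeds with retention and gives an SN2-competent secondary triflate whose stereocentre comes from the chiral pool.

Step 11
Reactants: 13 trans-fused hydroazulenone; 15 ethyl (2S)-2-(triflyloxy)propanoate
Product: 17 γ-keto ester (7R,11S) [ethyl (2S)-2-(6-oxo-hydroazulen-7-yl)propanoate], via lithium enolate 16 (not isolated)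
Conditions: LiN(iPr)2, THF, −78 °C; then 15, THF/DMPU, −78 to −40 °C
Reagents that add atoms: none
Why: kinetic deprotonation occurs at the C7 methylene (C5–H is tertiary and hindered), and SN2 alkylation of the enolate by the α-triflyloxy ester sets C11 by inversion (S-triflate to 11S) and C7 by stereoelectronically favoured axial attack on the conformationally locked trans-fused enolate, on the face syn to H5, which places the new chain as in the target.

Step 12
Reactants: 17 γ-keto ester
Product: 19 cis-fused γ-lactone (O6–C12; 6S hydroxyl oxygen cis to the C7 chain), via hydroxy ester 18 (not isolated)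
Conditions: NaBH4, CeCl3·7H2O, MeOH/THF, −40 °C; then PPTS (cat.), benzene, 50 °C
Reagents that add atoms: none
Why: Luche-type hydride reduction delivers hydride to C6 along the axial trajectory anti to the axial C7 substituent, so the C6 hydroxyl forms cis to the side chain and closes onto the ester to give the cis-fused lactone, which protects O6 and stops epimerisation at C7.

Step 13
Reactants: 19 cis-fused γ-lactone
Product: 20 (9S,10R)-9,10-epoxy lactone
Conditions: mCPBA, NaHCO3, CH2Cl2, 0 °C
Reagents that add atoms: 3-chloroperbenzoic acid, OOC(=O)c1cccc(Cl)c1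
Why: Prilezhaev epoxidation takes place at the only alkene and from the convex face of the cycloheptene opposite the C5–C6–C7 bridge, which puts the C9 oxygen cis to H1 as the target requires.

Step 14
Reactants: 20 epoxy lactone
Product: 21 allylic alcohol lactone (9S hydroxyl, C10 exocyclic methylene)
Conditions: Cp2TiCl2 (2.5 equiv), Mn dust, THF, rt (Cp2TiCl formed in the flask); dilute aqueous HCl work-up
Reagents that add atoms: none
Why: trivalent titanium (Cp2TiCl) opens the epoxide homolytically at the tertiary C10–O bond and the tertiary centre then loses hydrogen from the least hindered β-position, the methyl group, which gives the exocyclic methylene while the C9–O bond and its configuration stay untouched (radical epoxide-to-allylic-alcohol isomerisation).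

Step 15
Reactants: 21 allylic alcohol lactone
Product: 22 dihydroxy Weinreb amide (C6–OH and C9–OH free)
Conditions: MeNH(OMe)·HCl, AlMe3, CH2Cl2, 0 °C to rt; used at once
Reagents that add atoms: N,O-dimethylhydroxylamine hydrochloride, CNOC.Cl
Why: aluminium amide aminolysis (Weinreb amide formation) opens the γ-lactone without epimerising C11, frees O6 and leaves C12 at a level that can be reduced to the aldehyde.

Step 16
Reactants: 22 dihydroxy Weinreb amide
Product: 23 bis(tert-butyldimethylsilyl) ether (O6 and O9)
Conditions: tBuMe2SiOTf, 2,6-lutidine, CH2Cl2, −78 to 0 °C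
Reagents that add atoms: tert-butyldimethylsilyl trifluoromethanesulfonate, CC(C)(C)[Si](C)(C)OS(=O)(=O)C(F)(F)F
Why: silylation with the silyl triflate protects the hindered C6 hydroxyl and the allylic C9 hydroxyl in one operation and blocks relactonisation.

Step 17
Reactants: 23 bis-silyl ether
Product: 24 C4 tertiary alcohol
Conditions: HF·pyridine, pyridine, THF, 0 °C
Reagents that add atoms: none
Why: fluoride-mediated desilylation is much faster for a triethylsilyl ether than for tert-butyldimethylsilyl ethers, so the tertiary C4 hydroxyl should be unmasked selectively.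

Step 18
Reactants: 24 C4 tertiary alcohol
Product: 25 C3=C4 cyclopentene Weinreb amide
Conditions: SOCl2, pyridine, CH2Cl2, −30 to 0 °C
Reagents that add atoms: none
Why: dehydration through the chlorosulfite in pyridine is an anti (E2) elimination, and because H5 is syn to the C4 oxygen only the anti C3–H (Zaitsev, endocyclic) or a methyl hydrogen can be lost, the former being expected to dominate and to give the C3=C4 alkene without touching C5.

Step 19
Reactants: 25 C3=C4 cyclopentene Weinreb amide
Product: 26 C12 aldehyde
Conditions: iBu2AlH, THF, −78 °C; Rochelle salt work-up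
Reagents that add atoms: none
Why: hydride addition to the Weinreb amide gives a chelated tetrahedral intermediate that collapses to the aldehyde only on work-up, so there is no over-reduction and C11 should not epimerise.

Step 20
Reactants: 27 3-methylbut-3-en-2-one
Product: 28 trimethyl[(3-methylbuta-1,3-dien-2-yl)oxy]silane
Conditions: Me3SiOTf, Et3N, Et2O, 0 °C
Reagents that add atoms: trimethylsilyl trifluoromethanesulfonate, C[Si](C)(C)OS(=O)(=O)C(F)(F)F
Why: soft enolisation with silyl triflate and amine converts the methyl ketone into its 2-silyloxy diene, and no stereocentre is involved.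

Step 21
Reactants: 26 C12 aldehyde; 28 silyl dienol ether
Product: 29 β-hydroxy enone (12S)
Conditions: BF3·OEt2, CH2Cl2, −78 °C
Reagents that add atoms: none
Why: Mukaiyama aldol addition through an open transition state follows the Felkin–Anh model (C7 as the large group anti to the nucleophile, the C11 methyl as the medium group), which should give the 11,12-syn adduct, that is 12S.

Step 22
Reactants: 29 β-hydroxy enone
Product: 30 β-acetoxy enone
Conditions: Ac2O, pyridine, DMAP (cat.), CH2Cl2, 0 °C
Reagents that add atoms: acetic anhydride, CC(=O)OC(C)=O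
Why: acylation of the only free hydroxyl places the acetate unambiguously on O12, and the mild conditions should avoid β-elimination.

Step 23
Reactants: 30 β-acetoxy enone
Product: 31 bis-silyl ether of the target (14R)
Conditions: (S)-2-methyl-CBS-oxazaborolidine (0.5 equiv), catecholborane, toluene, −78 °C
Reagents that add atoms: none
Why: Corey–Bakshi–Shibata reduction is reagent-controlled with the isopropenyl group as the large substituent, so the (S)-oxazaborolidine should deliver hydride to give the 14R allylic alcohol, and catecholborane does not hydroborate the 1,1-disubstituted alkenes at this temperature.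

Step 24
Reactants: 31 bis-silyl ether of the target
Product: 32 target CNP0281601.4
Conditions: HF·pyridine, pyridine, THF, 0 °C to rt
Reagents that add atoms: none
Why: buffered HF·pyridine cleaves both silyl ethers under conditions that should cause neither hydrolysis nor migration of the C12 acetate.

**Compound list**
1 | geranyl acetate | CC(C)=CCC/C(C)=C/COC(C)=O | starting material
2 | (2E,6E)-3,7-dimethyl-8-oxoocta-2,6-dien-1-yl acetate | O=C/C(C)=C/CC/C(C)=C/COC(C)=O | intermediate
3 | (2E,6E)-3,7-dimethylnona-2,6,8-trien-1-yl acetate | C=C/C(C)=C/CC/C(C)=C/COC(C)=O | intermediate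
4 | (2E,6E)-3,7-dimethylnona-2,6,8-trien-1-ol | C=C/C(C)=C/CC/C(C)=C/CO | intermediate
5 | [(2R,3R)-3-methyl-3-[(3E)-4-methylhexa-3,5-dien-1-yl]oxiran-2-yl]methanol | OC[C@H]1O[C@]1(C)CC/C=C(C)/C=C | intermediate
6 | (2S,3R)-3-methyl-3-[(3E)-4-methylhexa-3,5-dien-1-yl]oxirane-2-carbaldehyde | O=C[C@H]1O[C@]1(C)CC/C=C(C)/C=C | intermediate
7 | 1-[(2R,3R)-3-methyl-3-[(3E)-4-methylhexa-3,5-dien-1-yl]oxiran-2-yl]ethan-1-ol, carbinol epimers | CC(O)[C@H]1O[C@]1(C)CC/C=C(C)/C=C | intermediate
8 | 1-[(2S,3R)-3-methyl-3-[(3E)-4-methylhexa-3,5-dien-1-yl]oxiran-2-yl]ethan-1-one | CC(=O)[C@H]1O[C@]1(C)CC/C=C(C)/C=C | intermediate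
9 | lithium enolate of 8 (methyl side) | [Li]OC(=C)[C@H]1O[C@]1(C)CC/C=C(C)/C=C | intermediate
10 | triethylsilyl enol ether of 8 | C=C(O[Si](CC)(CC)CC)[C@H]1O[C@]1(C)CC/C=C(C)/C=C | intermediate
11 | O-triethylsilyl epoxonium triflate of 10 | C=C(O[Si](CC)(CC)CC)[C@H]1[O+]([Si](CC)(CC)CC)[C@]1(C)CC/C=C(C)/C=C.[O-]S(=O)(=O)C(F)(F)F | intermediate
12 | O-triethylsilyl oxocarbenium triflate of 13 | C1CC=C(C)[C@H]2CC[C@@](C)(O[Si](CC)(CC)CC)[C@@H]2C1=[O+][Si](CC)(CC)CC.[O-]S(=O)(=O)C(F)(F)F | intermediate
13 | trans-fused hydroazulenone, (1S,4R,5R), C6 ketone, C9=C10(CH3), C4 methyl and triethylsilyloxy | C1CC=C(C)[C@H]2CC[C@@](C)(O[Si](CC)(CC)CC)[C@@H]2C1=O | intermediate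
14 | ethyl (S)-lactate | C[C@H](O)C(=O)OCC | starting material
15 | ethyl (2S)-2-{[(trifluoromethyl)sulfonyl]oxy}propanoate | C[C@H](OS(=O)(=O)C(F)(F)F)C(=O)OCC | intermediate
16 | lithium C6(O)=C7 enolate of 13 | [Li]OC1=CCC=C(C)[C@H]2CC[C@@](C)(O[Si](CC)(CC)CC)[C@@H]21 | intermediate
17 | γ-keto ester, ethyl (2S)-2-[(7R)-6-oxo-hydroazulen-7-yl]propanoate, ring centres as in 13 | CCOC(=O)[C@@H](C)[C@H]1CC=C(C)[C@H]2CC[C@@](C)(O[Si](CC)(CC)CC)[C@@H]2C1=O | intermediate
18 | (6S)-hydroxy ester, hydroxyl cis to the C7 chain | CCOC(=O)[C@@H](C)[C@H]1CC=C(C)[C@H]2CC[C@@](C)(O[Si](CC)(CC)CC)[C@@H]2[C@H]1O | intermediate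
19 | cis-fused γ-lactone (O6–C12), 11S methyl, C4 triethylsilyl ether, C9=C10 alkene | O=C3[C@@H](C)[C@H]1CC=C(C)[C@H]2CC[C@@](C)(O[Si](CC)(CC)CC)[C@@H]2[C@H]1O3 | intermediate
20 | (9S,10R)-9,10-epoxide of 19, oxygen cis to H1 | O=C3[C@@H](C)[C@H]1C[C@@H]4O[C@]4(C)[C@H]2CC[C@@](C)(O[Si](CC)(CC)CC)[C@@H]2[C@H]1O3 | intermediate
21 | lactone with (9S)-hydroxyl and C10 exocyclic methylene | O=C3[C@@H](C)[C@H]1C[C@H](O)C(=C)[C@H]2CC[C@@](C)(O[Si](CC)(CC)CC)[C@@H]2[C@H]1O3 | intermediate
22 | N-methoxy-N-methyl amide with free C6 and C9 hydroxyls | CON(C)C(=O)[C@@H](C)[C@H]1C[C@H](O)C(=C)[C@H]2CC[C@@](C)(O[Si](CC)(CC)CC)[C@@H]2[C@H]1O | intermediate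
23 | 6,9-bis(tert-butyldimethylsilyl) ether of 22 | CON(C)C(=O)[C@@H](C)[C@H]1C[C@H](O[Si](C)(C)C(C)(C)C)C(=C)[C@H]2CC[C@@](C)(O[Si](CC)(CC)CC)[C@@H]2[C@H]1O[Si](C)(C)C(C)(C)C | intermediate
24 | C4 tertiary alcohol (triethylsilyl group removed) | CON(C)C(=O)[C@@H](C)[C@H]1C[C@H](O[Si](C)(C)C(C)(C)C)C(=C)[C@H]2CC[C@@](C)(O)[C@@H]2[C@H]1O[Si](C)(C)C(C)(C)C | intermediate
25 | Weinreb amide with C3=C4 cyclopentene | CON(C)C(=O)[C@@H](C)[C@H]1C[C@H](O[Si](C)(C)C(C)(C)C)C(=C)[C@H]2CC=C(C)[C@@H]2[C@H]1O[Si](C)(C)C(C)(C)C | intermediate
26 | C12 aldehyde (11S) | O=C[C@@H](C)[C@H]1C[C@H](O[Si](C)(C)C(C)(C)C)C(=C)[C@H]2CC=C(C)[C@@H]2[C@H]1O[Si](C)(C)C(C)(C)C | intermediate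
27 | 3-methylbut-3-en-2-one | CC(=O)C(C)=C | starting material
28 | trimethyl[(3-methylbuta-1,3-dien-2-yl)oxy]silane | C=C(O[Si](C)(C)C)C(C)=C | intermediate
29 | (12S)-β-hydroxy enone | C=C(C)C(=O)C[C@H](O)[C@@H](C)[C@H]1C[C@H](O[Si](C)(C)C(C)(C)C)C(=C)[C@H]2CC=C(C)[C@@H]2[C@H]1O[Si](C)(C)C(C)(C)C | intermediate
30 | (12S)-β-acetoxy enone | C=C(C)C(=O)C[C@H](OC(C)=O)[C@@H](C)[C@H]1C[C@H](O[Si](C)(C)C(C)(C)C)C(=C)[C@H]2CC=C(C)[C@@H]2[C@H]1O[Si](C)(C)C(C)(C)C | intermediate
31 | 6,9-bis(tert-butyldimethylsilyl) ether of the target (14R) | C=C(C)[C@H](O)C[C@H](OC(C)=O)[C@@H](C)[C@H]1C[C@H](O[Si](C)(C)C(C)(C)C)C(=C)[C@H]2CC=C(C)[C@@H]2[C@H]1O[Si](C)(C)C(C)(C)C | intermediate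
32 | CNP0281601.4 | C=C(C)[C@H](O)C[C@H](OC(C)=O)[C@@H](C)[C@H]1C[C@H](O)C(=C)[C@H]2CC=C(C)[C@@H]2[C@H]1O | target

**Totals and risks**
Total step count: 24 (22 on the main line plus two one-step reagent preparations, steps 10 and 20). Longest linear sequence: 22 steps (1–9, 11–19, 21–24).

Step 9. What may go wrong: the silylated epoxide ionises at its tertiary carbon C4 and rearranges by hydride or alkenyl shift before the diene arrives, or the partners close through the compact arrangement and give cis ring fusion. Fallback, a free oxyallyl cation route that sets out from 8 and comes back at 13: SmI2 (THF/MeOH, −90 °C) opens the epoxy ketone reductively at the α-carbon to β-hydroxy ketone F1 with C4 intact, and Et3SiOTf/2,6-lutidine gives silyl ether F2. LiN(iPr)2 forms the kinetic methyl-side lithium enolate F3, which N-bromosuccinimide converts into bromomethyl ketone F4. Et3N in 2,2,2-trifluoroethanol then generates the oxyallyl cation by enolisation toward C5 and loss of bromide from C7. Its intramolecular (4+3) cycloaddition across the three-atom tether is the long-established base/fluoroalcohol variant that favours trans-fused five–seven products, and it should give 13, with the C4 stereocentre (silyloxy group trans to C6 on the new ring) steering the face.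

Step 11. What may go wrong: alkylation on the other enolate face or on oxygen, elimination of the triflate to ethyl acrylate, or proton exchange that epimerises the axial product. Fallback, an auxiliary-controlled alkylation that sets out from 13 and comes back at 17: condensation of 13 with (R)-1-amino-2-(methoxymethyl)pyrrolidine gives RAMP hydrazone F5. LiN(iPr)2 gives lithium azaenolate F6 on the C7 side, and alkylation with 15 gives alkylated hydrazone F7, with the C7 face dictated by the auxiliary (Enders hydrazone alkylation) and C11 again set by inversion. Aqueous oxalic acid/Et2O cleaves the hydrazone without touching the alkene and returns 17.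

Step 18. What may go wrong: loss of a methyl proton gives the exocyclic C4 methylene isomer, which cannot be isomerised selectively once the C10 methylene is present. Fallback, elimination before C9/C10 are unmasked, which sets out from 20 and comes back at 25: Bu4NF removes the triethylsilyl group to give tertiary alcohol F8. SOCl2/pyridine gives ring alkene F10 together with any exocyclic isomer F9. Because the epoxide still masks C9–C10, F9 is then the only 1,1-disubstituted alkene and can be moved into the ring at C3=C4 by Co(salen)Cl/PhSiH3 hydrogen-atom-transfer isomerisation. Cp2TiCl converts the epoxide into allylic alcohol F11, aminolysis as in step 15 gives diol amide F12, and bis-silylation as in step 16 returns 25. This order also removes the need for the selective desilylation of step 17.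

**Further compounds**
F1 | step 9 | (4R)-4-hydroxy-4,8-dimethyldeca-7,9-dien-2-one-type β-hydroxy ketone from 8 | CC(=O)C[C@](C)(O)CC/C=C(C)/C=C
F2 | step 9 | triethylsilyl ether of F1 | CC(=O)C[C@](C)(O[Si](CC)(CC)CC)CC/C=C(C)/C=C
F3 | step 9 | kinetic lithium enolate of F2 (methyl side) | [Li]OC(=C)C[C@](C)(O[Si](CC)(CC)CC)CC/C=C(C)/C=C
F4 | step 9 | bromomethyl ketone from F3 | BrCC(=O)C[C@](C)(O[Si](CC)(CC)CC)CC/C=C(C)/C=C
F5 | step 11 | RAMP hydrazone of 13 (C=N geometry not fixed) | COC[C@H]1CCCN1N=C3CCC=C(C)[C@H]2CC[C@@](C)(O[Si](CC)(CC)CC)[C@@H]23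
F6 | step 11 | lithium azaenolate of F5 (C6=C7) | COC[C@H]1CCCN1N([Li])C3=CCC=C(C)[C@H]2CC[C@@](C)(O[Si](CC)(CC)CC)[C@@H]23
F7 | step 11 | RAMP hydrazone of 17 (7R,11S) | COC[C@H]1CCCN1N=C3[C@@H]([C@H](C)C(=O)OCC)CC=C(C)[C@H]2CC[C@@](C)(O[Si](CC)(CC)CC)[C@@H]23
F8 | step 18 | epoxy lactone with free C4 tertiary hydroxyl | O=C3[C@@H](C)[C@H]1C[C@@H]4O[C@]4(C)[C@H]2CC[C@@](C)(O)[C@@H]2[C@H]1O3
F9 | step 18 | epoxy lactone with exocyclic C4 methylene | O=C3[C@@H](C)[C@H]1C[C@@H]4O[C@]4(C)[C@H]2CCC(=C)[C@@H]2[C@H]1O3
F10 | step 18 | epoxy lactone with C3=C4 cyclopentene | O=C3[C@@H](C)[C@H]1C[C@@H]4O[C@]4(C)[C@H]2CC=C(C)[C@@H]2[C@H]1O3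
F11 | step 18 | lactone with (9S)-hydroxyl, C10 methylene and C3=C4 | O=C3[C@@H](C)[C@H]1C[C@H](O)C(=C)[C@H]2CC=C(C)[C@@H]2[C@H]1O3
F12 | step 18 | dihydroxy Weinreb amide with C3=C4 | CON(C)C(=O)[C@@H](C)[C@H]1C[C@H](O)C(=C)[C@H]2CC=C(C)[C@@H]2[C@H]1O
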